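**Retrosynthetic overview**

1. The target (19-O-acetylandrograpanin) is reached from a 3α-hydroxy bicycle (14-deoxyandrographolide) by C19 acetylation and Barton–McCombie removal of the C3 oxygen.
2. That bicycle comes from one epoxide-initiated, allylsilane-terminated cation–olefin bicyclisation of an acyclic epoxy alcohol: ring A closes first (C4–C5), ring B second (C9–C10), and the allylsilane leaves the exocyclic C8=C17 alkene.
3. The epoxide (C3 and C4, the first stereocentres) is set on an achiral triene by a hydroxyl-directed, peptide-organocatalysed asymmetric epoxidation of a Z-2-methylallylic alcohol; the Z geometry becomes the axial C19.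
4. The triene is assembled by B-alkyl Suzuki coupling (C2–C3) with (2Z)-3-iodo-2-methylprop-2-en-1-ol, Negishi coupling (C12–C13) with 3-bromofuran-2(5H)-one (butenolide ring carried in intact) and carbocupration/oxirane opening of a terminal alkyne (allylsilane and C9–C11).
5. The dienyne precursor comes from pent-4-ynal by two Wittig olefinations.

Assumption: the numbered starting materials are commercial and achiral, small reagents are listed under each step instead of being numbered, and atom labels C1–C20 are the labdane numbers of the target.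

**Route**

Step 1
Reactants: 1 pent-4-ynal; 2 2-(triphenyl-λ5-phosphanylidene)propanal
Product: 3 (2E)-2-methylhept-2-en-6-ynal
Conditions: CH2Cl2, 23 → 40 °C
Reagents that add atoms: none
Why: Wittig olefination with a stabilised ylide is E-selective and stops at the mono-adduct because the α-branched enal formed is far less electrophilic than 1.

Step 2
Reactants: 3 (2E)-2-methylhept-2-en-6-ynal
Product: 4 (3E)-3-methylocta-1,3-dien-7-yne
Conditions: Ph3PCH3Br, KOtBu, THF, 0 → 23 °C
Reagents that add atoms: methyltriphenylphosphonium bromide (C[P+](c1ccccc1)(c1ccccc1)c1ccccc1.[Br-])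
Why: Wittig methylenation of the enal carbonyl gives the 1,3-diene without touching the E-trisubstituted alkene or the terminal alkyne.

Step 3
Reactants: 4 (3E)-3-methylocta-1,3-dien-7-yne
Product: 6 (3Z,7E)-8-methyl-4-[(trimethylsilyl)methyl]deca-3,7,9-trien-1-ol, via alkenylcopper 5 (not isolated)
Conditions: Me3SiCH2MgCl, CuBr·SMe2, Et2O–SMe2, −45 → −20 °C; then oxirane, BF3·OEt2, −78 → −30 °C; aq NH4Cl
Reagents that add atoms: (trimethylsilyl)methylmagnesium chloride (C[Si](C)(C)C[Mg]Cl); oxirane (C1CO1)
Why: Normant carbocupration adds the silylmethyl group to the internal alkyne carbon and copper to the terminal one in a syn fashion, and BF3-assisted opening of oxirane with retention at the alkenyl–copper bond places CH2SiMe3 cis to the new hydroxyethyl chain, the allylsilane geometry needed for an equatorial C9 side chain.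

Step 4
Reactants: 6 (3Z,7E)-8-methyl-4-[(trimethylsilyl)methyl]deca-3,7,9-trien-1-ol
Product: 7 (3Z,7E)-1-iodo-8-methyl-4-[(trimethylsilyl)methyl]deca-3,7,9-triene
Conditions: PPh3, imidazole, I2, CH2Cl2, 0 °C
Reagents that add atoms: iodine ([I][I])
Why: Appel-type iodination displaces the primary alkoxyphosphonium by SN2 under buffered conditions that spare the allylsilane and the diene.

Step 5
Reactants: 7 (3Z,7E)-1-iodo-8-methyl-4-[(trimethylsilyl)methyl]deca-3,7,9-triene; 8 3-bromofuran-2(5H)-one
Product: 10 3-[(3Z,7E)-8-methyl-4-[(trimethylsilyl)methyl]deca-3,7,9-trien-1-yl]furan-2(5H)-one, via alkylzinc iodide 9 (not isolated)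
Conditions: Zn dust, LiCl, THF, 25 °C; then 8, Pd(OAc)2 (2 mol %), SPhos (4 mol %), THF, 25 °C
Reagents that add atoms: none
Why: LiCl-accelerated zinc insertion into the primary C–I bond followed by Negishi coupling at the alkenyl C–Br bond of 8 forms C12–C13 and brings in the butenolide intact without creating a stereocentre.

Step 6
Reactants: 11 prop-2-yn-1-ol
Product: 13 (2Z)-3-iodo-2-methylprop-2-en-1-ol, via alkenylmagnesium alkoxide 12 (not isolated)
Conditions: MeMgBr (2.5 equiv), CuI (10 mol %), Et2O, −10 → 20 °C; then I2, −78 → 0 °C; aq NH4Cl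
Reagents that add atoms: methylmagnesium bromide (C[Mg]Br); iodine ([I][I])
Why: Copper-catalysed anti-carbomagnesiation of the propargylic alkoxide (Duboudin reaction) proceeds through a five-membered magnesium chelate, so iodinolysis gives only the Z-iodoalkene with I and CH2OH cis.

Step 7
Reactants: 10 3-[(3Z,7E)-8-methyl-4-[(trimethylsilyl)methyl]deca-3,7,9-trien-1-yl]furan-2(5H)-one; 13 (2Z)-3-iodo-2-methylprop-2-en-1-ol
Product: 15 3-[(3Z,7E,11Z)-13-hydroxy-8,12-dimethyl-4-[(trimethylsilyl)methyl]trideca-3,7,11-trien-1-yl]furan-2(5H)-one, via alkylborane 14 (not isolated)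
Conditions: 9-BBN, THF, 0 → 23 °C; then 13, PdCl2(dppf) (5 mol %), AsPh3, Cs2CO3, DMF–H2O, 23 °C
Reagents that add atoms: none
Why: 9-BBN hydroborates only the terminal vinyl CH2 of the diene (anti-Markovnikov; the trisubstituted alkenes, allylsilane and butenolide are inert), and the primary alkylborane undergoes B-alkyl Suzuki–Miyaura coupling with the alkenyl iodide with retention of its Z geometry.

Step 8
Reactants: 15 3-[(3Z,7E,11Z)-13-hydroxy-8,12-dimethyl-4-[(trimethylsilyl)methyl]trideca-3,7,11-trien-1-yl]furan-2(5H)-one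
Product: 16 3-[(3Z,7E)-10-[(2R,3S)-3-(hydroxymethyl)-3-methyloxiran-2-yl]-8-methyl-4-[(trimethylsilyl)methyl]deca-3,7-dien-1-yl]furan-2(5H)-one
Conditions: aspartyl β-turn tetrapeptide catalyst (Boc-Asp-Pro-D-Val type, 10 mol %; enantiomeric series chosen for the C3 (R)/C4 (S) face), 30% aq H2O2, i-PrN=C=N-i-Pr, DMAP (10 mol %), CH2Cl2, 4 °C
Reagents that add atoms: hydrogen peroxide (OO)
Why: Proposed new method: the aspartic acid side chain of the peptide is turned over to a peracid by the carbodiimide and H2O2 while the peptide backbone hydrogen-bonds the allylic hydroxyl of 15, so oxygen is delivered intramolecularly (Henbest-type) only to the Z-2-methylallylic alkene and only to one enantiotopic face, setting C3 (R) and C4 (S) stereospecifically with CH2OH cis to C2, whereas the allylsilane and the isolated trisubstituted alkene lack the directing contact and the butenolide is electron-poor; the closest known reaction is aspartyl-peptide-catalysed hydroxyl-directed 2,3-epoxidation of farnesol, not yet shown for 2-methyl Z-allylic alcohols or beside an allylsilane.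

Step 9
Reactants: 16 3-[(3Z,7E)-10-[(2R,3S)-3-(hydroxymethyl)-3-methyloxiran-2-yl]-8-methyl-4-[(trimethylsilyl)methyl]deca-3,7-dien-1-yl]furan-2(5H)-one
Product: 17 14-deoxyandrographolide (3α,19-dihydroxy-ent-labda-8(17),13-dien-16,15-olide)
Conditions: MeAlCl2 (3 equiv), CH2Cl2, −78 °C; aq Rochelle salt
Reagents that add atoms: none
Why: In this Lewis-acid-promoted, epoxide-initiated, allylsilane-terminated cation–olefin bicyclisation through a chair–chair transition state, C5 attacks C4 anti to the epoxide oxygen (inversion, so the CH2OH that was cis to C2 becomes axial and the C3 hydroxyl equatorial), the E-alkene gives the trans ring fusion at C5/C10, the allylsilane geometry gives the equatorial side chain at C9, and loss of the silyl group from the β-silyl cation fixes the exocyclic C8=C17 alkene.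

Step 10
Reactants: 17 14-deoxyandrographolide
Product: 18 19-O-acetyl-14-deoxyandrographolide
Conditions: Ac2O (1.1 equiv), pyridine, CH2Cl2, 0 °C
Reagents that add atoms: acetic anhydride (CC(=O)OC(C)=O)
Why: Selective monoacylation of a 1,3-diol works because the primary C19 hydroxyl is acetylated much faster than the secondary C3 hydroxyl flanked by the quaternary C4.

Step 11
Reactants: 18 19-O-acetyl-14-deoxyandrographolide
Product: 19 19-O-acetyl-3-O-(1H-imidazol-1-ylcarbonothioyl)-14-deoxyandrographolide
Conditions: 1,1'-thiocarbonyldiimidazole, DMAP (cat.), ClCH2CH2Cl, 70 °C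
Reagents that add atoms: 1,1'-thiocarbonyldiimidazole (S=C(n1ccnc1)n1ccnc1)
Why: Thioacylation of the remaining secondary alcohol gives the radical-labile thiocarbamate (first half of a Barton–McCombie deoxygenation) under weakly basic conditions that limit acetate migration.

Step 12
Reactants: 19 19-O-acetyl-3-O-(1H-imidazol-1-ylcarbonothioyl)-14-deoxyandrographolide
Product: 20 19-O-acetylandrograpanin (19-acetoxy-ent-labda-8(17),13-dien-16,15-olide), the target
Conditions: Bu3SnH, AIBN (cat.), PhMe, 100 °C
Reagents that add atoms: none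
Why: In the Barton–McCombie radical deoxygenation the stannyl radical adds to C=S, β-scission releases the secondary C3 radical and hydrogen transfer from Bu3SnH gives the CH2 group, removing the C3 stereocentre and leaving C4, C5, C9 and C10 untouched.

**Compound list**

1 | pent-4-ynal | C#CCCC=O | starting material
2 | 2-(triphenyl-λ5-phosphanylidene)propanal | CC(C=O)=P(c1ccccc1)(c1ccccc1)c1ccccc1 | starting material
3 | (2E)-2-methylhept-2-en-6-ynal | C#CCC/C=C(\C)C=O | intermediate
4 | (3E)-3-methylocta-1,3-dien-7-yne | C#CCC/C=C(\C)C=C | intermediate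
5 | [(1Z,5E)-6-methyl-2-[(trimethylsilyl)methyl]octa-1,5,7-trien-1-yl]copper | [Cu]/C=C(C[Si](C)(C)C)/CC/C=C(\C)C=C | intermediate
6 | (3Z,7E)-8-methyl-4-[(trimethylsilyl)methyl]deca-3,7,9-trien-1-ol | OCC/C=C(C[Si](C)(C)C)/CC/C=C(\C)C=C | intermediate
7 | (3Z,7E)-1-iodo-8-methyl-4-[(trimethylsilyl)methyl]deca-3,7,9-triene | ICC/C=C(C[Si](C)(C)C)/CC/C=C(\C)C=C | intermediate
8 | 3-bromofuran-2(5H)-one | O=C1OCC=C1Br | starting material
9 | [(3Z,7E)-8-methyl-4-[(trimethylsilyl)methyl]deca-3,7,9-trien-1-yl]zinc iodide | I[Zn]CC/C=C(C[Si](C)(C)C)/CC/C=C(\C)C=C | intermediate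
10 | 3-[(3Z,7E)-8-methyl-4-[(trimethylsilyl)methyl]deca-3,7,9-trien-1-yl]furan-2(5H)-one | C=C/C(C)=C/CC/C(C[Si](C)(C)C)=C/CCC1=CCOC1=O | intermediate
11 | prop-2-yn-1-ol | C#CCO | starting material
12 | bromomagnesium (2Z)-3-(bromomagnesio)-2-methylprop-2-en-1-olate | Br[Mg]/C=C(C)\CO[Mg]Br | intermediate
13 | (2Z)-3-iodo-2-methylprop-2-en-1-ol | OC/C(C)=C\I | intermediate
14 | 9-[(3E,7Z)-3-methyl-10-(2-oxo-2,5-dihydrofuran-3-yl)-7-[(trimethylsilyl)methyl]deca-3,7-dien-1-yl]-9-borabicyclo[3.3.1]nonane | B1(CC/C(C)=C/CC/C(C[Si](C)(C)C)=C/CCC2=CCOC2=O)C3CCCC1CCC3 | intermediate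
15 | 3-[(3Z,7E,11Z)-13-hydroxy-8,12-dimethyl-4-[(trimethylsilyl)methyl]trideca-3,7,11-trien-1-yl]furan-2(5H)-one | OC/C(C)=C\CC/C(C)=C/CC/C(C[Si](C)(C)C)=C/CCC1=CCOC1=O | intermediate
16 | 3-[(3Z,7E)-10-[(2R,3S)-3-(hydroxymethyl)-3-methyloxiran-2-yl]-8-methyl-4-[(trimethylsilyl)methyl]deca-3,7-dien-1-yl]furan-2(5H)-one | OC[C@]1(C)O[C@@H]1CC/C(C)=C/CC/C(C[Si](C)(C)C)=C/CCC1=CCOC1=O | intermediate
17 | 14-deoxyandrographolide: 3-{2-[(1R,4aS,5R,6R,8aS)-6-hydroxy-5-(hydroxymethyl)-5,8a-dimethyl-2-methylidenedecahydronaphthalen-1-yl]ethyl}furan-2(5H)-one | C=C1CC[C@@H]2[C@](C)(CO)[C@H](O)CC[C@@]2(C)[C@@H]1CCC1=CCOC1=O | intermediate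
18 | 19-O-acetyl-14-deoxyandrographolide: [(1R,2R,4aS,5R,8aS)-2-hydroxy-1,4a-dimethyl-6-methylidene-5-[2-(2-oxo-2,5-dihydrofuran-3-yl)ethyl]decahydronaphthalen-1-yl]methyl acetate | C=C1CC[C@@H]2[C@](C)(COC(C)=O)[C@H](O)CC[C@@]2(C)[C@@H]1CCC1=CCOC1=O | intermediate
19 | 19-O-acetyl-3-O-(1H-imidazol-1-ylcarbonothioyl)-14-deoxyandrographolide (3R,4R,5S,9R,10S in labdane numbering) | C=C1CC[C@@H]2[C@](C)(COC(C)=O)[C@H](OC(=S)n3ccnc3)CC[C@@]2(C)[C@@H]1CCC1=CCOC1=O | intermediate
20 | 19-O-acetylandrograpanin: [(1R,4aS,5R,8aS)-1,4a-dimethyl-6-methylidene-5-[2-(2-oxo-2,5-dihydrofuran-3-yl)ethyl]decahydronaphthalen-1-yl]methyl acetate | C=C1CC[C@@H]2[C@](C)(COC(C)=O)CCC[C@@]2(C)[C@@H]1CCC1=CCOC1=O | target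

**Step count and risk**

Total step count: 12. Longest linear sequence: 11 steps (steps 1–5 and 7–12, from 1 to 20); step 6 is a one-step side branch.

The three steps most likely to fail:

Step 8, the proposed new peptide-catalysed epoxidation, may give low enantioselectivity on the 2-methyl Z-allylic alcohol or epoxidise the allylsilane in competition. The fallback is known chemistry: Katsuki–Sharpless asymmetric epoxidation of 15 with Ti(OiPr)4, L-(+)-diethyl tartrate and t-BuOOH over 4 Å molecular sieves in CH2Cl2 at −20 °C. This titanium tartrate system is also hydroxyl-directed and chemoselective for allylic alcohols. The natural tartrate, the one that gives (2S,3S)-epoxy alcohols from simple E-allylic alcohols, is predicted to attack the required face. The fallback sets out from 15, comes back to the route at 16 and makes no new compound.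

Step 9 may suffer from the free hydroxyl next to the epoxide: the aluminium alkoxide can trigger Payne-type or chloride opening instead of cyclisation. The fallback changes the substrate to the classical protected form. From 16, TBSCl and imidazole give the tert-butyldimethylsilyl ether of 16 F1. MeAlCl2 in CH2Cl2 at −78 °C then cyclises it to 19-O-(tert-butyldimethylsilyl)-14-deoxyandrographolide F2. Bu4NF in THF removes the silyl group and the sequence comes back to the route at 17.

Step 5 is exposed because 3-bromofuran-2(5H)-one is sensitive to bases and nucleophiles: the alkylzinc may add in conjugate fashion, or the alkylpalladium intermediate may undergo β-hydride elimination. The fallback reverses the polarity and sets out from 7 and 8. Silylation of 8 with i-Pr3SiOTf and Et3N gives 3-bromo-2-(triisopropylsilyloxy)furan F3. Bromine–lithium exchange with n-BuLi in THF at −78 °C and alkylation of the 3-lithiofuran with iodide 7 in THF/DMPU gives triisopropyl({3-[(3Z,7E)-8-methyl-4-[(trimethylsilyl)methyl]deca-3,7,9-trien-1-yl]furan-2-yl}oxy)silane F4. Hydrolysis of the silyl enol ether with aqueous HCl in THF comes back to the route at 10.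

**Further compounds**

F0 | step 8 | none | none
F1 | step 9 | 3-[(3Z,7E)-10-[(2R,3S)-3-{[(tert-butyldimethylsilyl)oxy]methyl}-3-methyloxiran-2-yl]-8-methyl-4-[(trimethylsilyl)methyl]deca-3,7-dien-1-yl]furan-2(5H)-one | CC(C)(C)[Si](C)(C)OC[C@]1(C)O[C@@H]1CC/C(C)=C/CC/C(C[Si](C)(C)C)=C/CCC1=CCOC1=O
F2 | step 9 | 19-O-(tert-butyldimethylsilyl)-14-deoxyandrographolide | C=C1CC[C@@H]2[C@](C)(CO[Si](C)(C)C(C)(C)C)[C@H](O)CC[C@@]2(C)[C@@H]1CCC1=CCOC1=O
F3 | step 5 | 3-bromo-2-(triisopropylsilyloxy)furan | CC(C)[Si](Oc1occc1Br)(C(C)C)C(C)C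
F4 | step 5 | triisopropyl({3-[(3Z,7E)-8-methyl-4-[(trimethylsilyl)methyl]deca-3,7,9-trien-1-yl]furan-2-yl}oxy)silane | CC(C)[Si](Oc1occc1CC/C=C(C[Si](C)(C)C)/CC/C=C(\C)C=C)(C(C)C)C(C)C
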